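**Plan**

- Names used: ring A is the benzene ring and ring B the pyran ring of the chromene at the alkene end; ring C and ring D are the benzene and pyran rings of the chromene at the stereocentre. Chromene numbering is O1, C2, C3, C4, C4a, C5–C8, C8a; the chain is Cα (on ring A), Cβ, Cγ (stereocentre, on ring C).
- Cuts: ring B at O1–C2 and C4–C4a together with the ring A C8–Cα bond and the Cα=Cβ double bond; ring D at the same two bonds; the ring C–Cγ bond.
- Enabling feature: in ring A the oxygen-bearing C8a lies between C8 (alkenyl) and C4a (pyran carbon), so both new C–C bonds are ortho to one phenolic oxygen. The parent 3,5-dimethoxyphenol has two equivalent ortho carbons, and a boron tether on its oxygen can deliver two different aldehydes in turn.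
- Forward order: a temporary lactol ring is made and opened in step 1, then ring D is closed, then aldehyde, phenol and prenal are joined in one flask, which forms the alkene and closes ring B last.
- Stereochemistry: the single (S) centre is set in step 1 by chiral secondary-amine (iminium) catalysis and is not touched again; the (E) alkene arises under thermodynamic control.

Key step: step 4

Remark (assumption): commercial crotonaldehyde is taken as the (E) isomer. The sense of induction in step 1 is assigned from the steric shielding model of the iminium ion; the enantiomeric catalyst is equally available if the sense proves opposite.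

**Route**

Step 1
Reactants: 1 3,5-dimethoxyphenol; 2 (E)-but-2-enal
Product: 4 2-[(2S)-4-hydroxybutan-2-yl]-3,5-dimethoxyphenol, via lactol 3 (not isolated)
Conditions: 1 (1.5 equiv), (R)-2-[diphenyl(trimethylsilyloxy)methyl]pyrrolidine (20 mol %), PhCO2H (20 mol %), toluene, 0 °C to rt; then NaBH4, MeOH, 0 °C
Reagents that add atoms: none
Why: Iminium-activated asymmetric Friedel–Crafts alkylation at an ortho carbon of the phenol, trapped as cyclic hemiacetal 3 (which releases the amine), in which the diphenyl(silyloxy)methyl group shields one face of the (E)-iminium ion so that the arene adds to the other and sets the (S) centre, followed by NaBH4 reduction of the lactol through its open hydroxy aldehyde form.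

Step 2
Reactants: 4 2-[(2S)-4-hydroxybutan-2-yl]-3,5-dimethoxyphenol; 5 3-methylbut-2-enal
Product: 8 (3S)-3-(5,7-dimethoxy-2,2-dimethyl-2H-chromen-8-yl)butan-1-ol, via benzodioxaborin 6 (not isolated), via dienone 7 (not isolated)
Conditions: 5 (3 equiv), PhB(OH)2 (2 equiv), EtCO2H (cat.), toluene, reflux, Dean–Stark; aq. NaOH wash
Reagents that add atoms: none
Why: Boronic acid templated ortho-condensation of a phenol with an enal (formal [3+3] annulation), in which the aryl borate delivers prenal to the only free ortho carbon to give 6, this collapses to dienone 7 and oxa-6π electrocyclisation closes ring D, while the primary alcohol forms only labile boronate esters that hydrolyse on work-up, the stereocentre is not involved and water is the only by-product.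

Step 3
Reactants: 8 (3S)-3-(5,7-dimethoxy-2,2-dimethyl-2H-chromen-8-yl)butan-1-ol
Product: 9 (3S)-3-(5,7-dimethoxy-2,2-dimethyl-2H-chromen-8-yl)butanal
Conditions: Dess–Martin periodinane, pyridine, CH2Cl2, 0 °C to rt
Reagents that add atoms: none
Why: Dess–Martin oxidation of a primary alcohol to the aldehyde under buffered, non-acidic conditions that should leave the electron-rich chromene untouched, the stereocentre being beta to the new carbonyl and therefore not epimerisable by enolisation.

Step 4
Reactants: 9 (3S)-3-(5,7-dimethoxy-2,2-dimethyl-2H-chromen-8-yl)butanal; 1 3,5-dimethoxyphenol; 5 3-methylbut-2-enal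
Product: 15 8-[(1E,3S)-3-(5,7-dimethoxy-2,2-dimethyl-2H-chromen-8-yl)but-1-en-1-yl]-5,7-dimethoxy-2,2-dimethyl-2H-chromene (target), via benzodioxaborin 10 (not isolated), via quinone methide 11 (not isolated), via alkenylphenol 12 (not isolated), via dienyl benzodioxaborin 13 (not isolated), via dienone 14 (not isolated)
Conditions: 1 (1.0 equiv), 9 (1.0 equiv), PhB(OH)2 (1.2 equiv), EtCO2H (0.3 equiv), toluene (0.05 M), reflux, Dean–Stark, until 9 and 10 are consumed; then 5 (3 equiv), reflux
Reagents that add atoms: none
Why: Proposed new method: a one-flask, three-component double ortho-functionalisation of phenol 1 on a phenylboron tether; the closest known reaction types are the boronic acid templated ortho-hydroxyalkylation of phenols with aldehydes via 4H-1,3,2-benzodioxaborins and the boronic acid mediated condensation of phenols with enals to 2H-chromenes, which are established separately but have not been run in sequence on one phenol. The aryl borate of 1 should deliver aldehyde 9 to an ortho carbon through a six-membered transition state to give 10; its benzylic C–O bond, flanked by an ortho and a para methoxy group, should ionise at reflux to quinone methide 11, and a [1,5]-hydrogen shift from the adjacent CH2 (or loss of that proton from the benzylic cation) should restore the phenol as the thermodynamically favoured (E)-alkenylphenol 12. The restored hydroxyl then takes up prenal 5 in the same way at the one ortho carbon left, 13 collapses to dienone 14, and a thermal disrotatory oxa-6π electrocyclisation closes pyran ring B by O1–C2 bond formation. No stereocentre is formed (C2 carries two methyl groups), and the (S) centre should survive because it is beta to the reacting carbonyl carbon and no cation, enol or carbanion is generated at it. The selectivity needed is ortho over para attack and the order in which the two aldehydes are used: the boron tether reaches ortho carbons only, the two ortho carbons of 1 are equivalent, and prenal is added only after 9 is consumed because pyran closure spends the hydroxyl that the first event regenerates.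

**Compound list**

1 | 3,5-dimethoxyphenol | COc1cc(O)cc(OC)c1 | starting material
2 | (E)-but-2-enal (crotonaldehyde) | C/C=C/C=O | starting material
3 | (4S)-5,7-dimethoxy-4-methyl-3,4-dihydro-2H-chromen-2-ol (both C2 epimers) | C[C@H]1CC(O)Oc2cc(OC)cc(OC)c21 | intermediate
4 | 2-[(2S)-4-hydroxybutan-2-yl]-3,5-dimethoxyphenol | C[C@@H](CCO)c1c(O)cc(OC)cc1OC | intermediate
5 | 3-methylbut-2-enal (prenal) | CC(C)=CC=O | starting material
6 | 8-[(2S)-4-hydroxybutan-2-yl]-5,7-dimethoxy-4-(2-methylprop-1-en-1-yl)-2-phenyl-4H-1,3,2-benzodioxaborin (both C4 epimers) | C[C@@H](CCO)c1c(OC)cc(OC)c2c1OB(c1ccccc1)OC2C=C(C)C | intermediate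
7 | 2-[(2S)-4-hydroxybutan-2-yl]-3,5-dimethoxy-6-(3-methylbut-2-en-1-ylidene)cyclohexa-2,4-dien-1-one | C[C@@H](CCO)C1=C(OC)C=C(OC)C(=CC=C(C)C)C1=O | intermediate
8 | (3S)-3-(5,7-dimethoxy-2,2-dimethyl-2H-chromen-8-yl)butan-1-ol | C[C@@H](CCO)c1c(OC)cc(OC)c2c1OC(C)(C)C=C2 | intermediate
9 | (3S)-3-(5,7-dimethoxy-2,2-dimethyl-2H-chromen-8-yl)butanal | C[C@@H](CC=O)c1c(OC)cc(OC)c2c1OC(C)(C)C=C2 | intermediate
10 | 4-[(2S)-2-(5,7-dimethoxy-2,2-dimethyl-2H-chromen-8-yl)propyl]-5,7-dimethoxy-2-phenyl-4H-1,3,2-benzodioxaborin (both C4 epimers) | COc1cc(OC)c2c(c1)OB(c1ccccc1)OC2C[C@H](C)c1c(OC)cc(OC)c2c1OC(C)(C)C=C2 | intermediate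
11 | 6-[(3S)-3-(5,7-dimethoxy-2,2-dimethyl-2H-chromen-8-yl)butylidene]-3,5-dimethoxycyclohexa-2,4-dien-1-one | O=C1C=C(OC)C=C(OC)C1=CC[C@H](C)c1c(OC)cc(OC)c2c1OC(C)(C)C=C2 | intermediate
12 | 2-[(1E,3S)-3-(5,7-dimethoxy-2,2-dimethyl-2H-chromen-8-yl)but-1-en-1-yl]-3,5-dimethoxyphenol | COc1cc(O)c(/C=C/[C@H](C)c2c(OC)cc(OC)c3c2OC(C)(C)C=C3)c(OC)c1 | intermediate
13 | 8-[(1E,3S)-3-(5,7-dimethoxy-2,2-dimethyl-2H-chromen-8-yl)but-1-en-1-yl]-5,7-dimethoxy-4-(2-methylprop-1-en-1-yl)-2-phenyl-4H-1,3,2-benzodioxaborin (both C4 epimers) | COc1cc(OC)c(/C=C/[C@H](C)c2c(OC)cc(OC)c3c2OC(C)(C)C=C3)c2c1C(C=C(C)C)OB(c1ccccc1)O2 | intermediate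
14 | 2-[(1E,3S)-3-(5,7-dimethoxy-2,2-dimethyl-2H-chromen-8-yl)but-1-en-1-yl]-3,5-dimethoxy-6-(3-methylbut-2-en-1-ylidene)cyclohexa-2,4-dien-1-one | COC1=CC(OC)=C(/C=C/[C@H](C)c2c(OC)cc(OC)c3c2OC(C)(C)C=C3)C(=O)C1=CC=C(C)C | intermediate
15 | 8-[(1E,3S)-3-(5,7-dimethoxy-2,2-dimethyl-2H-chromen-8-yl)but-1-en-1-yl]-5,7-dimethoxy-2,2-dimethyl-2H-chromene | COc1cc(OC)c(/C=C/[C@H](C)c2c(OC)cc(OC)c3c2OC(C)(C)C=C3)c2c1C=CC(C)(C)O2 | target

**Summary**

Total step count: 4. Longest linear sequence: 4 steps from phenol 1, which enters a second time in step 4.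

**Steps most likely to fail**

1. Step 4 (proposed new method). The sequence may stall at benzodioxaborin 10. Material may also be lost through capture of quinone methide 11 by a second electron-rich arene instead of the hydrogen shift, through acid-promoted oligomerisation of the hydroxystyrene, or through incomplete (E) selectivity. The fallback sets out from 9 and 1 and uses known chemistry. Phenol 1 is converted into 1,3-dimethoxy-5-(methoxymethoxy)benzene F1 (MOMCl, i-Pr2NEt, CH2Cl2). F1 is lithiated between the acetal and a methoxy group (n-BuLi, TMEDA, THF, 0 °C) and added to aldehyde 9 at −78 °C to give (3S)-1-[2,4-dimethoxy-6-(methoxymethoxy)phenyl]-3-(5,7-dimethoxy-2,2-dimethyl-2H-chromen-8-yl)butan-1-ol F2 as a mixture of carbinol epimers. Dilute aqueous HCl in THF at 40 °C should cleave the acetal and dehydrate the trialkoxybenzylic alcohol, so the route is rejoined at alkenylphenol 12. Compound 12 is then condensed with 5 as a separate operation (PhB(OH)2, EtCO2H, toluene, reflux) to reach 15.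

2. Step 1. Para attack on the phenol may compete with ortho attack, a second alkylation may occur, and facial selectivity may be modest with the small methyl-substituted enal. The fallback sets out from commercial 5,7-dimethoxy-4-methyl-2H-chromen-2-one F3. Its conjugated double bond is reduced with a copper hydride catalyst (Cu(OAc)2·H2O, DTBM-SEGPHOS in the enantiomer that delivers the (S) product, polymethylhydrosiloxane, t-BuOH, toluene) to give (4S)-5,7-dimethoxy-4-methyl-3,4-dihydro-2H-chromen-2-one F4. LiAlH4 in THF then opens the lactone and the route is rejoined at diol 4. Over-reduction to lactol 3 during the first operation is harmless because it converges on 4.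

3. Step 2. The free primary hydroxyl may interfere through boronate formation or acylation by the carboxylic acid, and condensation at the methoxy-flanked ortho carbon may be slow. The fallback sets out from 4. The phenol alone is O-alkylated with 3-chloro-3-methylbut-1-yne (DBU, cat. CuCl2, MeCN, 0 °C) to give (3S)-3-{2,4-dimethoxy-6-[(2-methylbut-3-yn-2-yl)oxy]phenyl}butan-1-ol F5. Heating in N,N-diethylaniline at 140–180 °C should trigger aromatic propargyl Claisen rearrangement to the free ortho carbon, [1,5]-hydrogen shift and oxa-6π electrocyclisation, rejoining the route at 8.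

**Further compounds**

F1 | step 4 | 1,3-dimethoxy-5-(methoxymethoxy)benzene | COCOc1cc(OC)cc(OC)c1
F2 | step 4 | (3S)-1-[2,4-dimethoxy-6-(methoxymethoxy)phenyl]-3-(5,7-dimethoxy-2,2-dimethyl-2H-chromen-8-yl)butan-1-ol (both carbinol epimers) | COCOc1cc(OC)cc(OC)c1C(O)C[C@H](C)c1c(OC)cc(OC)c2c1OC(C)(C)C=C2
F3 | step 1 | 5,7-dimethoxy-4-methyl-2H-chromen-2-one | CC1=CC(=O)Oc2cc(OC)cc(OC)c12
F4 | step 1 | (4S)-5,7-dimethoxy-4-methyl-3,4-dihydro-2H-chromen-2-one | C[C@H]1CC(=O)Oc2cc(OC)cc(OC)c21
F5 | step 2 | (3S)-3-{2,4-dimethoxy-6-[(2-methylbut-3-yn-2-yl)oxy]phenyl}butan-1-ol | C[C@@H](CCO)c1c(OC)cc(OC)cc1OC(C)(C)C#C
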